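**Strategy.** The bromocyclohexane is cut into a four-carbon unit, CH2(C13)–CH(C14)–CMe2(C15)–CH(C10), and the two-carbon unit CH2(C12)–C(CH3)O(C11). The oxygen on C11 and the oxygen that precedes bromine on C14 stand cis-1,4 on this ring, so an isopropenyl(dimethyl)silyl ether of an enantiopure C14 carbinol carries the two-carbon unit as a temporary tether. One stannane-mediated radical cascade (6-endo, then 6-exo onto a vinyl sulfone) closes C12–C13 and C10–C11 and gives a 2-oxa-3-silabicyclo[2.2.2]octane. The sulfone then joins a geraniol-derived C1–C8 chloro diol; bromoetherification builds the tetrahydropyran, Tamao oxidation unveils the C11 and C14 hydroxyls, and the C14 alcohol is inverted to the bromide.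

Key step: step 7

Locants used below: C1 = CH2Cl, C2 = CH(OH), C3 and C7 = the two O-bearing carbons of the tetrahydropyran (C4, C5 = CH2, C6 = CHBr), C8, C9 = the CH2CH2 link, C10 = cyclohexane CH, C11 = C(CH3)OH, C12, C13 = ring CH2, C14 = CHBr, C15 = CMe2.
Assumption: compounds 1, 2, 5, 9, 10 and 15 and the reagents named under Conditions are purchased.

Step 1
Reactants: 1 4-(2-methylprop-1-en-1-yl)morpholine; 2 acetyl chloride
Product: 4 2,2-dimethyl-3-oxobutanal, via iminium chloride 3 (not isolated)
Conditions: Et2O, 0 °C to rt; then 1 M HCl, rt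
Reagents that add atoms: water, O
Why: Stork enamine C-acylation: the β,β-disubstituted enamine is acylated at carbon to the quaternary iminium salt, whose hydrolysis gives the non-enolisable keto aldehyde.

Step 2
Reactants: 4 2,2-dimethyl-3-oxobutanal; 5 diethyl [(phenylsulfonyl)methyl]phosphonate
Product: 6 (E)-3,3-dimethyl-5-(phenylsulfonyl)pent-4-en-2-one
Conditions: LiCl, DBU, MeCN, 0 °C to rt
Reagents that add atoms: none
Why: Horner–Wadsworth–Emmons olefination under Masamune–Roush conditions attacks only the aldehyde (the ketone is flanked by a quaternary carbon) and gives the (E)-vinyl sulfone.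

Step 3
Reactants: 6 (E)-3,3-dimethyl-5-(phenylsulfonyl)pent-4-en-2-one
Product: 7 (E)-1-bromo-3,3-dimethyl-5-(phenylsulfonyl)pent-4-en-2-one
Conditions: Br2 (1.0 equiv), MeOH, 0 °C to rt; then H2O
Reagents that add atoms: bromine, BrBr
Why: Acid-mediated α-bromination of a ketone through its enol: the methyl group is the only enolisable position and the electron-poor vinyl sulfone does not add bromine.

Step 4
Reactants: 7 (E)-1-bromo-3,3-dimethyl-5-(phenylsulfonyl)pent-4-en-2-one
Product: 8 (2R,4E)-1-bromo-3,3-dimethyl-5-(phenylsulfonyl)pent-4-en-2-ol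
Conditions: (R)-2-methyl-CBS-oxazaborolidine (10 mol %), BH3·SMe2, THF, −20 °C; MeOH quench
Reagents that add atoms: none
Why: Corey–Bakshi–Shibata reduction: with the tert-alkyl group as the large and CH2Br as the small substituent the (R)-catalyst should deliver hydride to the face that gives the (R)-bromohydrin, which sets the C14 stereocentre; borane leaves the vinyl sulfone alone at −20 °C.

Step 5
Reactants: 9 isopropenylmagnesium bromide; 10 dichlorodimethylsilane (3 equiv)
Product: 11 chloro(dimethyl)(prop-1-en-2-yl)silane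
Conditions: THF, −78 °C to rt; distillation
Reagents that add atoms: none
Why: Nucleophilic substitution at silicon by the Grignard reagent, held at mono-substitution by the excess of dichlorosilane.

Step 6
Reactants: 8 (2R,4E)-1-bromo-3,3-dimethyl-5-(phenylsulfonyl)pent-4-en-2-ol; 11 chloro(dimethyl)(prop-1-en-2-yl)silane
Product: 12 {[(2R,4E)-1-bromo-3,3-dimethyl-5-(phenylsulfonyl)pent-4-en-2-yl]oxy}(dimethyl)(prop-1-en-2-yl)silane
Conditions: imidazole, CH2Cl2, 0 °C
Reagents that add atoms: none
Why: O-Silylation of the secondary alcohol with a chlorosilane and a mild base that does not close the bromohydrin to an epoxide; the stereocentre is not touched.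

Step 7
Reactants: 12 {[(2R,4E)-1-bromo-3,3-dimethyl-5-(phenylsulfonyl)pent-4-en-2-yl]oxy}(dimethyl)(prop-1-en-2-yl)silane
Product: 14 (1S,4R,5R)-3,3,4,6,6-pentamethyl-5-[(phenylsulfonyl)methyl]-2-oxa-3-silabicyclo[2.2.2]octane, via monocyclic α-silyl radical 13 (not isolated)
Conditions: Bu3SnH (1.3 equiv) and AIBN (0.2 equiv) by syringe pump over 10 h, benzene (5 mM), 80 °C
Reagents that add atoms: none
Why: Bu3Sn• abstracts bromine from C13 and the primary radical adds to the terminal CH2 of the silicon-bound isopropenyl group (6-endo-trig, the mode expected when the internal alkene carbon is fully substituted and a tertiary α-silyl radical results), which forms C12–C13 and an oxasilacyclohexane; this nucleophilic radical 13 then closes 6-exo-trig onto the β-carbon of the (E)-vinyl sulfone (C10–C11, the carbocycle) and the α-sulfonyl radical takes hydrogen from Bu3SnH. The closest known reaction type is the tin hydride cyclisation of β-oxy radicals onto alkenylsilyl ether tethers (temporary silicon connection), here followed by a second ring closure onto an electron-poor alkene. C11 is fixed by the tether: silicon must end on the ring face of the C14 oxygen (cis-1,4), so the configuration set in step 4 is relayed to C11. C10 is set in the second closure, where the sulfonylmethyl arm should turn away from the SiMe2 group toward the CH2–CH2 bridge, which places it trans to the future C11 hydroxyl. The step needs the second cyclisation to outrun hydrogen transfer to 13; high dilution, slow addition of the stannane, the gem-dimethyl group and the strongly radicophilic vinyl sulfone serve this, and a bromide is used so that halogen abstraction beats stannyl addition to the sulfone.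

Step 8
Reactants: 15 geraniol
Product: 16 (2R,3R)-2,3-epoxygeraniol
Conditions: Ti(OiPr)4 (5 mol %), D-(−)-diethyl tartrate (7 mol %), t-BuOOH, 4 Å MS, CH2Cl2, −20 °C
Reagents that add atoms: tert-butyl hydroperoxide, CC(C)(C)OO
Why: Sharpless asymmetric epoxidation: the allylic hydroxyl directs the titanium–tartrate catalyst to the 2,3-alkene only, and D-(−)-tartrate gives the (2R,3R)-epoxide (C2 and C3).

Step 9
Reactants: 16 (2R,3R)-2,3-epoxygeraniol
Product: 17 (2S,3R)-2-(chloromethyl)-3-methyl-3-(4-methylpent-3-en-1-yl)oxirane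
Conditions: PPh3, CCl4, NaHCO3, reflux
Reagents that add atoms: carbon tetrachloride, ClC(Cl)(Cl)Cl
Why: Appel chlorination of the primary alcohol under buffered, neutral conditions; the epoxide and both stereocentres stay intact.

Step 10
Reactants: 17 (2S,3R)-2-(chloromethyl)-3-methyl-3-(4-methylpent-3-en-1-yl)oxirane
Product: 18 (2S,3S)-1-chloro-3,7-dimethyloct-6-ene-2,3-diol
Conditions: HClO4 (cat.), THF/H2O, 0 °C
Reagents that add atoms: water, O
Why: Acid-catalysed epoxide hydrolysis: water opens the protonated epoxide at the tertiary carbon C3 with inversion while the C2–O bond is kept, which gives the (2S,3S)-chloro diol; the α-chlorine disfavours opening at C2.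

Step 11
Reactants: 18 (2S,3S)-1-chloro-3,7-dimethyloct-6-ene-2,3-diol
Product: 19 (2S,3S)-2-[(tert-butyldimethylsilyl)oxy]-1-chloro-3,7-dimethyloct-6-en-3-ol
Conditions: TBSOTf (1.05 equiv), 2,6-lutidine, CH2Cl2, −78 °C
Reagents that add atoms: tert-butyldimethylsilyl triflate, CC(C)(C)[Si](C)(C)OS(=O)(=O)C(F)(F)F
Why: Silyl ether formation, selective for the secondary over the tertiary hydroxyl at −78 °C with one equivalent of triflate; the C3 hydroxyl stays free for the later ether closure.

Step 12
Reactants: 19 (2S,3S)-2-[(tert-butyldimethylsilyl)oxy]-1-chloro-3,7-dimethyloct-6-en-3-ol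
Product: 20 (2E,6S,7S)-7-[(tert-butyldimethylsilyl)oxy]-8-chloro-2,6-dimethyloct-2-ene-1,6-diol
Conditions: SeO2 (cat.), t-BuOOH, salicylic acid (cat.), CH2Cl2, rt
Reagents that add atoms: tert-butyl hydroperoxide, CC(C)(C)OO
Why: Selenium dioxide allylic oxidation (ene reaction then [2,3]-sigmatropic shift), catalytic in selenium, which oxidises the (E)-methyl group of the trisubstituted alkene to the (E)-allylic alcohol.

Step 13
Reactants: 20 (2E,6S,7S)-7-[(tert-butyldimethylsilyl)oxy]-8-chloro-2,6-dimethyloct-2-ene-1,6-diol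
Product: 21 (2E,6S,7S)-1-bromo-7-[(tert-butyldimethylsilyl)oxy]-8-chloro-2,6-dimethyloct-2-en-6-ol
Conditions: CBr4, PPh3, CH2Cl2, 0 °C
Reagents that add atoms: carbon tetrabromide, BrC(Br)(Br)Br
Why: Appel bromination of the primary allylic alcohol at 0 °C, at which the tertiary alcohol and the silyl ether do not react.

Step 14
Reactants: 14 bicyclic siloxane sulfone; 21 allylic bromide
Product: 22 coupled sulfone (14 alkylated at its PhSO2-bearing carbon C9 by C8 of 21; (6E,2S,3S) in the chain, C9 epimers)
Conditions: LDA (1.1 equiv) on 14, THF/DMPU, −78 °C; then 21 as its lithium alkoxide (LiHMDS, 1.0 equiv, THF, −78 °C), −78 to −30 °C; aq. NH4Cl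
Reagents that add atoms: none
Why: Alkylation of an α-sulfonyl carbanion by a primary allylic bromide (SN2, Julia-type fragment coupling) forms the C8–C9 bond; the amide base does not attack silicon, the tertiary hydroxyl travels as its lithium alkoxide, and the new centre at C9 is erased in step 15.

Step 15
Reactants: 22 coupled sulfone
Product: 23 alkene (22 with H in place of PhSO2; C6=C7 (E), C3–OH free, C2–OTBS, C1–Cl, Si–O bridge intact)
Conditions: SmI2, HMPA, THF, t-BuOH, −20 °C
Reagents that add atoms: none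
Why: Reductive desulfonylation by single-electron transfer from SmI2/HMPA; the homoallylic alkene, the primary chloride, the silyl ether and the Si–O bridge should not be reduced at −20 °C.

Step 16
Reactants: 23 alkene
Product: 24 bromotetrahydropyran ((2S,3S,6R,7S); Si–O bridge intact)
Conditions: 2,4,4,6-tetrabromocyclohexa-2,5-dienone (TBCO, 1.1 equiv), MeNO2, 0 °C
Reagents that add atoms: 2,4,4,6-tetrabromocyclohexa-2,5-dienone, O=C1C(Br)=CC(Br)(Br)C=C1Br
Why: Bromoetherification: the bromonium ion of the only remaining alkene is opened by the C3 hydroxyl at the tertiary carbon C7 (6-endo, Markovnikov), anti addition to the (E)-alkene fixes C6 relative to C7, and the chair that keeps the bulky CH(OTBS)CH2Cl group equatorial and the C3 methyl axial (cis to the C7 methyl) should lead to the (6R,7S) isomer; the C11 oxygen is still masked as C–Si and cannot compete.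

Step 17
Reactants: 24 bromotetrahydropyran
Product: 25 diol (C11–OH and C14–OH cis on the cyclohexane, 14S; C2–OTBS)
Conditions: 30% H2O2, KF, KHCO3, THF/MeOH, 50 °C
Reagents that add atoms: hydrogen peroxide, OO
Why: Tamao–Fleming oxidation: hydroperoxide adds to the fluoride-activated alkoxysilane, C11 migrates from silicon to oxygen with retention and the Si–O–C14 bond is hydrolysed, which frees the cis-1,4-diol.

Step 18
Reactants: 25 diol
Product: 26 dibromide (14R; C2–OTBS)
Conditions: CBr4, P(n-C8H17)3, toluene, 70 °C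
Reagents that add atoms: carbon tetrabromide, BrC(Br)(Br)Br
Why: Appel bromination with a trialkylphosphine: bromide displaces the axial C14 alkoxyphosphonium group from the rear (SN2, inversion) to give the equatorial (14R)-bromide; the tertiary C11 hydroxyl is not substituted and, being cis, cannot attack C14 from the rear.

Step 19
Reactants: 26 dibromide
Product: 27 target CNP0182369.1
Conditions: HF·pyridine, THF, 0 °C to rt
Reagents that add atoms: none
Why: Fluoride-mediated cleavage of the silyl ether under acidic conditions, which cannot close the chlorohydrin to an epoxide or displace the secondary bromides.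

**Compound list**

1 | 4-(2-methylprop-1-en-1-yl)morpholine | CC(C)=CN1CCOCC1 | starting material
2 | acetyl chloride | CC(Cl)=O | starting material
3 | 4-(2,2-dimethyl-3-oxobutylidene)morpholin-4-ium chloride | CC(=O)C(C)(C)C=[N+]1CCOCC1.[Cl-] | intermediate
4 | 2,2-dimethyl-3-oxobutanal | CC(=O)C(C)(C)C=O | intermediate
5 | diethyl [(phenylsulfonyl)methyl]phosphonate | CCOP(=O)(CS(=O)(=O)c1ccccc1)OCC | starting material
6 | (E)-3,3-dimethyl-5-(phenylsulfonyl)pent-4-en-2-one | CC(=O)C(C)(C)/C=C/S(=O)(=O)c1ccccc1 | intermediate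
7 | (E)-1-bromo-3,3-dimethyl-5-(phenylsulfonyl)pent-4-en-2-one | O=C(CBr)C(C)(C)/C=C/S(=O)(=O)c1ccccc1 | intermediate
8 | (2R,4E)-1-bromo-3,3-dimethyl-5-(phenylsulfonyl)pent-4-en-2-ol | O[C@@H](CBr)C(C)(C)/C=C/S(=O)(=O)c1ccccc1 | intermediate
9 | isopropenylmagnesium bromide | C=C(C)[Mg]Br | starting material
10 | dichlorodimethylsilane | C[Si](C)(Cl)Cl | starting material
11 | chloro(dimethyl)(prop-1-en-2-yl)silane | C=C(C)[Si](C)(C)Cl | intermediate
12 | {[(2R,4E)-1-bromo-3,3-dimethyl-5-(phenylsulfonyl)pent-4-en-2-yl]oxy}(dimethyl)(prop-1-en-2-yl)silane | C=C(C)[Si](C)(C)O[C@@H](CBr)C(C)(C)/C=C/S(=O)(=O)c1ccccc1 | intermediate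
13 | (6S)-2,2,3-trimethyl-6-[(E)-2-methyl-4-(phenylsulfonyl)but-3-en-2-yl]-1-oxa-2-silacyclohexan-3-yl radical | C[C]1CC[C@@H](C(C)(C)/C=C/S(=O)(=O)c2ccccc2)O[Si]1(C)C | intermediate
14 | (1S,4R,5R)-3,3,4,6,6-pentamethyl-5-[(phenylsulfonyl)methyl]-2-oxa-3-silabicyclo[2.2.2]octane | CC1(C)[C@@H](O2)CC[C@@](C)([Si]2(C)C)[C@@H]1CS(=O)(=O)c1ccccc1 | intermediate
15 | geraniol, (2E)-3,7-dimethylocta-2,6-dien-1-ol | CC(C)=CCC/C(C)=C/CO | starting material
16 | (2R,3R)-2,3-epoxygeraniol | CC(C)=CCC[C@@]1(C)O[C@@H]1CO | intermediate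
17 | (2S,3R)-2-(chloromethyl)-3-methyl-3-(4-methylpent-3-en-1-yl)oxirane | CC(C)=CCC[C@@]1(C)O[C@@H]1CCl | intermediate
18 | (2S,3S)-1-chloro-3,7-dimethyloct-6-ene-2,3-diol | CC(C)=CCC[C@](C)(O)[C@H](O)CCl | intermediate
19 | (2S,3S)-2-[(tert-butyldimethylsilyl)oxy]-1-chloro-3,7-dimethyloct-6-en-3-ol | CC(C)=CCC[C@](C)(O)[C@H](O[Si](C)(C)C(C)(C)C)CCl | intermediate
20 | (2E,6S,7S)-7-[(tert-butyldimethylsilyl)oxy]-8-chloro-2,6-dimethyloct-2-ene-1,6-diol | OC/C(C)=C/CC[C@](C)(O)[C@H](O[Si](C)(C)C(C)(C)C)CCl | intermediate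
21 | (2E,6S,7S)-1-bromo-7-[(tert-butyldimethylsilyl)oxy]-8-chloro-2,6-dimethyloct-2-en-6-ol | BrC/C(C)=C/CC[C@](C)(O)[C@H](O[Si](C)(C)C(C)(C)C)CCl | intermediate
22 | coupled sulfone: 14 carrying on its PhSO2-bearing carbon (C9) the (2E,6S,7S)-7-(TBSO)-8-chloro-6-hydroxy-2,6-dimethyloct-2-enyl group of 21; C9 epimers | CC1(C)[C@@H](O2)CC[C@@](C)([Si]2(C)C)[C@@H]1C(C/C(C)=C/CC[C@](C)(O)[C@H](O[Si](C)(C)C(C)(C)C)CCl)S(=O)(=O)c1ccccc1 | intermediate
23 | alkene: 22 with H in place of PhSO2 (C6=C7 E; 2S,3S) | CC1(C)[C@@H](O2)CC[C@@](C)([Si]2(C)C)[C@@H]1CC/C(C)=C/CC[C@](C)(O)[C@H](O[Si](C)(C)C(C)(C)C)CCl | intermediate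
24 | bromotetrahydropyran (2S,3S,6R,7S) with the C11–Si–O–C14 bridge | CC1(C)[C@@H](O2)CC[C@@](C)([Si]2(C)C)[C@@H]1CC[C@]1(C)O[C@](C)([C@H](O[Si](C)(C)C(C)(C)C)CCl)CC[C@H]1Br | intermediate
25 | diol: 24 with C11–OH and (14S)-C14–OH in place of the silicon bridge | CC1(C)[C@@H](O)CC[C@@](C)(O)[C@@H]1CC[C@]1(C)O[C@](C)([C@H](O[Si](C)(C)C(C)(C)C)CCl)CC[C@H]1Br | intermediate
26 | dibromide: 25 with (14R)-Br in place of the C14 hydroxyl; C2–OTBS | CC1(C)[C@H](Br)CC[C@@](C)(O)[C@@H]1CC[C@]1(C)O[C@](C)([C@H](O[Si](C)(C)C(C)(C)C)CCl)CC[C@H]1Br | intermediate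
27 | CNP0182369.1 (2S,3S,6R,7S,10R,11R,14R) | CC1(C)[C@H](Br)CC[C@@](C)(O)[C@@H]1CC[C@]1(C)O[C@](C)([C@H](O)CCl)CC[C@H]1Br | target

**Step count.** Total: 19 steps. Longest linear sequence: 12 steps (steps 1–4, 6, 7, then 14–19; equally steps 8–13, then 14–19).

**Steps most likely to fail**

1. Step 7. Process at risk: hydrogen transfer from the stannane to the monocyclic radical 13 before the boat-like 6-exo closure, or closure with the sulfonylmethyl arm on the silicon side. Fallback, setting out from 6 and returning at 25: LDA (THF, −78 °C) converts 6 into its only possible enolate, which adds to tert-butyl methacrylate and then closes onto the vinyl sulfone (anionic Michael–Michael annulation, the same two bonds) to give the racemic keto ester F1. Trifluoroacetic acid frees the keto acid F2. Photocatalytic decarboxylative oxygenation under O2 gives the tertiary hydroperoxide F3, which PPh3 reduces in the same flask to the hydroxy ketone F4; oxygen should trap the planar C11 radical on the equatorial side, away from the axial C15 methyl, whatever the configuration of F1. Reagent-controlled (R)-CBS reduction should turn the (10R,11R) half of the racemate into the axial (14S) alcohol, the diol sulfone F5, which is separated from the equatorial alcohol formed from the other enantiomer. TESOTf gives the bis(triethylsilyl) ether F6, which is coupled with 21 as in step 14 to the coupled sulfone F7, desulfonylated as in step 15 to the alkene F8 and cyclised as in step 16 to the bromotetrahydropyran F9. PPTS in MeOH then removes both triethylsilyl groups, keeps the TBS ether and gives 25.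

2. Step 16. Process at risk: 5-exo closure at C6 to a tetrahydrofuran and bromonium formation on the wrong alkene face. Fallback, setting out from 23 and returning at 24: Hg(OCOCF3)2 in MeNO2 at −20 °C adds reversibly and in the Markovnikov sense, so the six-membered ether is reached under thermodynamic control, and KBr work-up gives the organomercury bromide F10. Br2 and LiBr in pyridine under O2 then replace mercury by bromine through the C6 radical, which should take bromine on the less hindered equatorial side, to give 24.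

3. Step 18. Process at risk: E2 loss of the axial leaving group toward C13 (alkene formation) in place of substitution at the neopentyl carbinol. Fallback, setting out from 25 and returning at 26: Dess–Martin oxidation gives the ketone F11, hydrazine the hydrazone F12, and NBS/pyridine (Barton-type hydrazone oxidation) the vinyl bromide F13, whose double bond can only lie at C13=C14 because C15 is quaternary. Hydrogen-atom-transfer hydrogenation (Mn(dpm)3, PhSiH3, t-BuOOH, i-PrOH), which reduces haloalkenes without loss of halogen, should then deliver hydrogen to the C14 α-bromo radical on the axial side and give the equatorial bromide 26.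

**Further compounds**

F1 | step 7 | tert-butyl 1,3,3-trimethyl-4-oxo-2-[(phenylsulfonyl)methyl]cyclohexane-1-carboxylate (racemic, C1 epimers) | CC1(C)C(=O)CCC(C)(C(=O)OC(C)(C)C)C1CS(=O)(=O)c1ccccc1
F2 | step 7 | 1,3,3-trimethyl-4-oxo-2-[(phenylsulfonyl)methyl]cyclohexane-1-carboxylic acid (racemic) | CC1(C)C(=O)CCC(C)(C(=O)O)C1CS(=O)(=O)c1ccccc1
F3 | step 7 | 4-hydroperoxy-2,2,4-trimethyl-3-[(phenylsulfonyl)methyl]cyclohexan-1-one (racemic, OOH trans to the sulfonylmethyl group; one enantiomer drawn) | CC1(C)C(=O)CC[C@@](C)(OO)[C@@H]1CS(=O)(=O)c1ccccc1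
F4 | step 7 | 4-hydroxy-2,2,4-trimethyl-3-[(phenylsulfonyl)methyl]cyclohexan-1-one (racemic, OH trans to the sulfonylmethyl group; one enantiomer drawn) | CC1(C)C(=O)CC[C@@](C)(O)[C@@H]1CS(=O)(=O)c1ccccc1
F5 | step 7 | diol sulfone: 1,3,3-trimethyl-2-[(phenylsulfonyl)methyl]cyclohexane-1,4-diol with the target configuration at C10 and C11 and (14S)-OH | CC1(C)[C@@H](O)CC[C@@](C)(O)[C@@H]1CS(=O)(=O)c1ccccc1
F6 | step 7 | bis(triethylsilyl) ether of F5 | CC1(C)[C@@H](O[Si](CC)(CC)CC)CC[C@@](C)(O[Si](CC)(CC)CC)[C@@H]1CS(=O)(=O)c1ccccc1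
F7 | step 7 | coupled sulfone: F6 alkylated at its sulfonyl carbon by C8 of 21 (C9 epimers) | CC1(C)[C@@H](O[Si](CC)(CC)CC)CC[C@@](C)(O[Si](CC)(CC)CC)[C@@H]1C(C/C(C)=C/CC[C@](C)(O)[C@H](O[Si](C)(C)C(C)(C)C)CCl)S(=O)(=O)c1ccccc1
F8 | step 7 | alkene: F7 with H in place of PhSO2 | CC1(C)[C@@H](O[Si](CC)(CC)CC)CC[C@@](C)(O[Si](CC)(CC)CC)[C@@H]1CC/C(C)=C/CC[C@](C)(O)[C@H](O[Si](C)(C)C(C)(C)C)CCl
F9 | step 7 | bromotetrahydropyran with C11–OTES and C14–OTES | CC1(C)[C@@H](O[Si](CC)(CC)CC)CC[C@@](C)(O[Si](CC)(CC)CC)[C@@H]1CC[C@]1(C)O[C@](C)([C@H](O[Si](C)(C)C(C)(C)C)CCl)CC[C@H]1Br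
F10 | step 16 | organomercury bromide: 24 with HgBr in place of the C6 bromine | CC1(C)[C@@H](O2)CC[C@@](C)([Si]2(C)C)[C@@H]1CC[C@]1(C)O[C@](C)([C@H](O[Si](C)(C)C(C)(C)C)CCl)CC[C@H]1[Hg]Br
F11 | step 18 | C14 ketone of 25 | CC1(C)C(=O)CC[C@@](C)(O)[C@@H]1CC[C@]1(C)O[C@](C)([C@H](O[Si](C)(C)C(C)(C)C)CCl)CC[C@H]1Br
F12 | step 18 | C14 hydrazone of F11 | CC1(C)C(=NN)CC[C@@](C)(O)[C@@H]1CC[C@]1(C)O[C@](C)([C@H](O[Si](C)(C)C(C)(C)C)CCl)CC[C@H]1Br
F13 | step 18 | vinyl bromide (C13=C14, Br on C14) | CC1(C)C(Br)=CC[C@@](C)(O)[C@@H]1CC[C@]1(C)O[C@](C)([C@H](O[Si](C)(C)C(C)(C)C)CCl)CC[C@H]1Br
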